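**Plan** (hexahydroazulene numbering: C8a = quaternary C–Me, C3 = C–iPr, C3a = ring-fusion sp2 carbon, C6 = carbon bearing CH2O, C7 = vinylic CH, C8 = CH2 next to C8a)
- Retrosynthesis cuts, in order: the vanillate O–CH2 ester bond; the ring bond C7–C8, which opens the seven-membered ring; the C3=C3a double bond of the cyclopentene (diketone coupling); the C1–C8a bond (Michael addition); the C3a–C8a and C6–C7 bonds (two Claisen-type acylations).
- Forward: acyclic keto diester → quaternary centre → five-membered ring (step 3) → seven-membered ring by C7–C8 coupling (step 9) → ester reduction and vanillate ester.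
- Enabling feature: C8 is a CH2 on the quaternary C8a, so a zinc or palladium alkyl at C8 has no β-hydrogen; C7 is the β-carbon of the C6 acrylate unit of the seven-membered ring, so it can be carried as an (E)-enol triflate whose geometry becomes the cis ring alkene.
- Helpers: iodide/zinc at C8, triflate at C7 and the ethyl ester at C6 (the last is reduced to the CH2O carbon in step 10).
- Stereochemistry: C8a is the only stereocentre; it is set as a quaternary centre in the catalytic asymmetric Michael addition (step 2) and is not touched afterwards.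

Key step: step 9

Assumption: 4-methylpent-1-en-3-one and ethyl 5-chloro-5-oxopentanoate are taken as purchasable; the sense of induction in step 2 is assigned by analogy, and the antipodal ligand is used if the facial selectivity proves opposite.

Step 1
Reactants: 1 tert-butyl propanoate; 2 ethyl 5-chloro-5-oxopentanoate
Product: 3 1-tert-butyl 7-ethyl 2-methyl-3-oxoheptanedioate (racemic)
Conditions: LDA (2.1 equiv), THF, −78 °C; then 2, −78 → 0 °C
Reagents that add atoms: none
Why: Crossed Claisen C-acylation of a tert-butyl ester lithium enolate by an acid chloride, which reacts far faster than the ethyl ester; the second equivalent of enolate deprotonates the more acidic β-keto ester and so prevents diacylation.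

Step 2
Reactants: 3 1-tert-butyl 7-ethyl 2-methyl-3-oxoheptanedioate; 4 4-methylpent-1-en-3-one
Product: 5 1-tert-butyl 7-ethyl (2S)-2-methyl-2-(4-methyl-3-oxopentyl)-3-oxoheptanedioate
Conditions: [Pd((S)-BINAP)(H2O)2](OTf)2 (5 mol%), THF, −20 °C
Reagents that add atoms: none
Why: Catalytic asymmetric Michael addition of an α-methyl β-keto tert-butyl ester to a vinyl ketone through a chiral square-planar Pd(II) enolate, in which the BINAP ligand shields one enolate face so that C2 becomes the quaternary (S) centre.

Step 3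
Reactants: 5 1-tert-butyl 7-ethyl (2S)-2-methyl-2-(4-methyl-3-oxopentyl)-3-oxoheptanedioate
Product: 6 tert-butyl (1S)-2-(4-ethoxy-4-oxobutyl)-1-methyl-3-(propan-2-yl)cyclopent-2-ene-1-carboxylate
Conditions: TiCl3(DME)1.5, Zn–Cu, DME, reflux, slow addition
Reagents that add atoms: none
Why: Intramolecular McMurry coupling of the 1,5-diketone (ketyl coupling to a titanium pinacolate, then deoxygenation) should give the tetrasubstituted cyclopentene, because ketone–ketone coupling is faster than ketone–ester coupling and the quaternary centre cannot epimerise.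

Step 4
Reactants: 6 tert-butyl (1S)-2-(4-ethoxy-4-oxobutyl)-1-methyl-3-(propan-2-yl)cyclopent-2-ene-1-carboxylate
Product: 8 (1S)-2-(4-ethoxy-4-oxobutyl)-1-methyl-3-(propan-2-yl)cyclopent-2-ene-1-carboxylic acid, via trimethylsilyl ester 7 (not isolated)
Conditions: TMSOTf, 2,6-lutidine, CH2Cl2, 0 °C; aqueous work-up
Reagents that add atoms: trimethylsilyl trifluoromethanesulfonate, C[Si](C)(C)OS(=O)(=O)C(F)(F)F (its Me3Si group is present in 7 only)
Why: Silyl triflate-mediated tert-butyl ester cleavage (loss of 2-methylpropene) under buffered, non-protic conditions leaves the ethyl ester intact and avoids protonating the tetrasubstituted alkene, which would lead to γ-lactonisation.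

Step 5
Reactants: 8 (1S)-2-(4-ethoxy-4-oxobutyl)-1-methyl-3-(propan-2-yl)cyclopent-2-ene-1-carboxylic acid
Product: 9 ethyl 4-[(5S)-5-(hydroxymethyl)-5-methyl-2-(propan-2-yl)cyclopent-1-en-1-yl]butanoate
Conditions: BH3·THF, THF, 0 °C → rt; MeOH quench
Reagents that add atoms: none
Why: Borane reduces a carboxylic acid through its acyloxyborane much faster than an ester, and the tetrasubstituted alkene flanked by C8a and the isopropyl group should hydroborate only slowly.

Step 6
Reactants: 9 ethyl 4-[(5S)-5-(hydroxymethyl)-5-methyl-2-(propan-2-yl)cyclopent-1-en-1-yl]butanoate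
Product: 10 ethyl 4-[(5S)-5-(iodomethyl)-5-methyl-2-(propan-2-yl)cyclopent-1-en-1-yl]butanoate
Conditions: I2, PPh3, imidazole, toluene, 70 °C
Reagents that add atoms: iodine, II
Why: Appel-type iodination through the alkoxyphosphonium salt needs heat at the neopentyl carbon, and if the ring alkene participates, iodide should reopen the cyclopropylcarbinyl cation at the same unhindered CH2 and return the same primary iodide.

Step 7
Reactants: 10 ethyl 4-[(5S)-5-(iodomethyl)-5-methyl-2-(propan-2-yl)cyclopent-1-en-1-yl]butanoate; 11 ethyl formate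
Product: 12 ethyl 2-formyl-4-[(5S)-5-(iodomethyl)-5-methyl-2-(propan-2-yl)cyclopent-1-en-1-yl]butanoate (C2 epimers, in equilibrium with the enol)
Conditions: LDA, THF, −78 °C; then HCO2Et, −78 → 0 °C
Reagents that add atoms: none
Why: Crossed Claisen formylation of the ester enolate introduces the future C7, while the neopentyl iodide has no β-hydrogen for elimination and is inert to SN2 attack at this temperature.

Step 8
Reactants: 12 ethyl 2-formyl-4-[(5S)-5-(iodomethyl)-5-methyl-2-(propan-2-yl)cyclopent-1-en-1-yl]butanoate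
Product: 13 ethyl (2E)-2-{2-[(5S)-5-(iodomethyl)-5-methyl-2-(propan-2-yl)cyclopent-1-en-1-yl]ethyl}-3-[(trifluoromethanesulfonyl)oxy]prop-2-enoate
Conditions: Tf2O, iPr2NEt, CH2Cl2, −78 °C
Reagents that add atoms: trifluoromethanesulfonic anhydride, O=S(=O)(OS(=O)(=O)C(F)(F)F)C(F)(F)F
Why: O-sulfonylation of the non-chelated ammonium enolate of an α-formyl ester should place the triflate anti to the ester and cis to the alkyl chain (stereodefined enol sulfonate formation), which is the (E) geometry that the ring closure requires.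

Step 9
Reactants: 13 ethyl (2E)-2-{2-[(5S)-5-(iodomethyl)-5-methyl-2-(propan-2-yl)cyclopent-1-en-1-yl]ethyl}-3-[(trifluoromethanesulfonyl)oxy]prop-2-enoate
Product: 15 ethyl (8aR)-8a-methyl-3-(propan-2-yl)-1,2,4,5,8,8a-hexahydroazulene-6-carboxylate, via alkylzinc iodide 14 (not isolated)
Conditions: Zn dust (TMSCl/1,2-dibromoethane-activated), LiCl, THF, 40 °C; then Pd(OAc)2 (5 mol%), SPhos (10 mol%), THF, 50 °C, slow addition (ca. 5 mM)
Reagents that add atoms: zinc, [Zn] (present in 14 only)
Why: Pd(0) inserts into the vinyl C–OTf bond of 14 with retention, the tethered neopentyl-type alkylzinc transmetalates intramolecularly, and reductive elimination from the eight-membered palladacycle forms the C7–C8 bond (intramolecular Negishi sp3–sp2 coupling; closest known type: coupling of alkylzinc halides with enol triflates and its ring-closing variants). The cycloheptene closes by direct coupling of the two chain termini, and the (E) geometry of the triflate (OTf cis to the tether) maps onto the cis ring alkene, so C6=C7 is delivered in place and conjugated with the ester. No new stereocentre forms; C8a, set in step 2, is quaternary and untouched. Ring closure must beat oligomerisation (slow addition, high dilution), and the alkyl metal must survive: C8 sits on the quaternary C8a, so neither the alkylzinc nor the alkylpalladium has a β-hydrogen to eliminate. Zinc insertion is chemoselective for the C–I bond over the enol triflate and the ester, and Heck-type attack of the vinylpalladium on C3=C3a is disfavoured because that alkene is tetrasubstituted and flanked by C8a and the isopropyl group.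

Step 10
Reactants: 15 ethyl (8aR)-8a-methyl-3-(propan-2-yl)-1,2,4,5,8,8a-hexahydroazulene-6-carboxylate
Product: 16 [(8aR)-8a-methyl-3-(propan-2-yl)-1,2,4,5,8,8a-hexahydroazulen-6-yl]methanol
Conditions: DIBAL-H (2.5 equiv), CH2Cl2, −78 °C; Rochelle salt work-up
Reagents that add atoms: none
Why: DIBAL-H reduces an α,β-unsaturated ester by 1,2-addition to the allylic alcohol without touching either alkene.

Step 11
Reactants: 16 [(8aR)-8a-methyl-3-(propan-2-yl)-1,2,4,5,8,8a-hexahydroazulen-6-yl]methanol; 17 4-hydroxy-3-methoxybenzoic acid (vanillic acid)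
Product: 18 [(8aR)-8a-methyl-3-(propan-2-yl)-1,2,4,5,8,8a-hexahydroazulen-6-yl]methyl 4-hydroxy-3-methoxybenzoate (target)
Conditions: PPh3, DIAD, THF, 0 °C → rt
Reagents that add atoms: none
Why: Mitsunobu esterification, in which the carboxylic acid is far more acidic than the phenol and so reacts as the carboxylate, displacing the primary allylic oxyphosphonium by SN2 with no protecting group on the phenol.

**Compound list**
1 | tert-butyl propanoate | CCC(=O)OC(C)(C)C | starting material
2 | ethyl 5-chloro-5-oxopentanoate | CCOC(=O)CCCC(Cl)=O | starting material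
3 | 1-tert-butyl 7-ethyl 2-methyl-3-oxoheptanedioate (racemic) | CCOC(=O)CCCC(=O)C(C)C(=O)OC(C)(C)C | intermediate
4 | 4-methylpent-1-en-3-one | CC(C)C(=O)C=C | starting material
5 | 1-tert-butyl 7-ethyl (2S)-2-methyl-2-(4-methyl-3-oxopentyl)-3-oxoheptanedioate | CC(C)(C)OC(=O)[C@@](C(=O)CCCC(=O)OCC)(C)CCC(=O)C(C)C | intermediate
6 | tert-butyl (1S)-2-(4-ethoxy-4-oxobutyl)-1-methyl-3-(propan-2-yl)cyclopent-2-ene-1-carboxylate | CC(C)(C)OC(=O)[C@@]1(C)CCC(C(C)C)=C1CCCC(=O)OCC | intermediate
7 | trimethylsilyl (1S)-2-(4-ethoxy-4-oxobutyl)-1-methyl-3-(propan-2-yl)cyclopent-2-ene-1-carboxylate (not isolated) | C[Si](C)(C)OC(=O)[C@@]1(C)CCC(C(C)C)=C1CCCC(=O)OCC | intermediate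
8 | (1S)-2-(4-ethoxy-4-oxobutyl)-1-methyl-3-(propan-2-yl)cyclopent-2-ene-1-carboxylic acid | OC(=O)[C@@]1(C)CCC(C(C)C)=C1CCCC(=O)OCC | intermediate
9 | ethyl 4-[(5S)-5-(hydroxymethyl)-5-methyl-2-(propan-2-yl)cyclopent-1-en-1-yl]butanoate | OC[C@@]1(C)CCC(C(C)C)=C1CCCC(=O)OCC | intermediate
10 | ethyl 4-[(5S)-5-(iodomethyl)-5-methyl-2-(propan-2-yl)cyclopent-1-en-1-yl]butanoate | IC[C@@]1(C)CCC(C(C)C)=C1CCCC(=O)OCC | intermediate
11 | ethyl formate | CCOC=O | starting material
12 | ethyl 2-formyl-4-[(5S)-5-(iodomethyl)-5-methyl-2-(propan-2-yl)cyclopent-1-en-1-yl]butanoate (C2 epimers/enol) | IC[C@@]1(C)CCC(C(C)C)=C1CCC(C=O)C(=O)OCC | intermediate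
13 | ethyl (2E)-2-{2-[(5S)-5-(iodomethyl)-5-methyl-2-(propan-2-yl)cyclopent-1-en-1-yl]ethyl}-3-[(trifluoromethanesulfonyl)oxy]prop-2-enoate | IC[C@@]1(C)CCC(C(C)C)=C1CC/C(=C\OS(=O)(=O)C(F)(F)F)C(=O)OCC | intermediate
14 | {[(1S)-2-{(3E)-3-(ethoxycarbonyl)-4-[(trifluoromethanesulfonyl)oxy]but-3-en-1-yl}-1-methyl-3-(propan-2-yl)cyclopent-2-en-1-yl]methyl}(iodo)zinc (not isolated) | I[Zn]C[C@@]1(C)CCC(C(C)C)=C1CC/C(=C\OS(=O)(=O)C(F)(F)F)C(=O)OCC | intermediate
15 | ethyl (8aR)-8a-methyl-3-(propan-2-yl)-1,2,4,5,8,8a-hexahydroazulene-6-carboxylate | CCOC(=O)C1=CC[C@@]2(C)CCC(C(C)C)=C2CC1 | intermediate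
16 | [(8aR)-8a-methyl-3-(propan-2-yl)-1,2,4,5,8,8a-hexahydroazulen-6-yl]methanol | OCC1=CC[C@@]2(C)CCC(C(C)C)=C2CC1 | intermediate
17 | 4-hydroxy-3-methoxybenzoic acid | COc1cc(C(=O)O)ccc1O | starting material
18 | [(8aR)-8a-methyl-3-(propan-2-yl)-1,2,4,5,8,8a-hexahydroazulen-6-yl]methyl 4-hydroxy-3-methoxybenzoate | COc1cc(C(=O)OCC2=CC[C@@]3(C)CCC(C(C)C)=C3CC2)ccc1O | target

**Total step count:** 11. **Longest linear sequence:** 11 steps (from 1 and 2).

**Steps most likely to fail**

1. Step 9 (ring closure). What may go wrong: incomplete zinc insertion at the hindered neopentyl iodide, protodemetalation, intermolecular coupling instead of ring closure, or erosion of the (E) geometry from step 8; the iodide itself (step 6) may also rearrange through homoallylic participation. Fallback with reversed polarity, which avoids any leaving group or metal at C8: it sets out from alcohol 9. Silylation (TBSCl, imidazole) should give the tert-butyldimethylsilyl ether F1. Formylation (LDA, HCO2Et) should give the α-formyl ester F2, and triflation (Tf2O, iPr2NEt) the (E)-enol triflate F3. Desilylation (HF·pyridine) should give the neopentyl alcohol F4, and Dess–Martin oxidation the non-enolisable aldehyde F5. Intramolecular Nozaki–Hiyama–Kishi reaction (CrCl2, cat. NiCl2, DMF, high dilution) should close the same C7–C8 bond to the ring allylic alcohol F6 (C8 epimers). Acylation with methyl chloroformate should give the allylic methyl carbonate F7. Palladium-catalysed reduction with formic acid/triethylamine through the π-allyl complex, followed by DBU to bring any β,γ-isomer into conjugation, comes back to the route at 15.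

2. Step 3 (cyclopentene formation). What may go wrong: ketone–ester coupling or simple ketone reduction competes, or the hindered titanium pinacolate is not deoxygenated. Fallback by stepwise coupling and syn-elimination: it sets out from diketone 5. Samarium diiodide-mediated pinacol cyclisation should give the cis-cyclopentane-1,2-diol F8. Thiophosgene/DMAP should give the cyclic thiocarbonate F9. Corey–Hopkins olefination (1,3-dimethyl-2-phenyl-1,3,2-diazaphospholidine, 40 °C) comes back to the route at 6.

3. Step 2 (quaternary centre). What may go wrong: poor facial selectivity with this long-chain acyclic donor, or polymerisation of the vinyl ketone before addition. Fallback with auxiliary control instead of a chiral Lewis acid: it sets out from β-keto ester 3. Condensation with D-valine diethylamide (the L-form if the sense requires) should give the chiral enamino ester F10. Copper(II) acetate-catalysed Michael addition to 4 should give the imine adduct F11. Mild acidic hydrolysis releases the auxiliary and comes back to the route at 5.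

**Further compounds**
F1 | step 9 | ethyl 4-[(5S)-5-{[(tert-butyldimethylsilyl)oxy]methyl}-5-methyl-2-(propan-2-yl)cyclopent-1-en-1-yl]butanoate | CC(C)(C)[Si](C)(C)OC[C@@]1(C)CCC(C(C)C)=C1CCCC(=O)OCC
F2 | step 9 | ethyl 4-[(5S)-5-{[(tert-butyldimethylsilyl)oxy]methyl}-5-methyl-2-(propan-2-yl)cyclopent-1-en-1-yl]-2-formylbutanoate | CC(C)(C)[Si](C)(C)OC[C@@]1(C)CCC(C(C)C)=C1CCC(C=O)C(=O)OCC
F3 | step 9 | ethyl (2E)-2-{2-[(5S)-5-{[(tert-butyldimethylsilyl)oxy]methyl}-5-methyl-2-(propan-2-yl)cyclopent-1-en-1-yl]ethyl}-3-[(trifluoromethanesulfonyl)oxy]prop-2-enoate | CC(C)(C)[Si](C)(C)OC[C@@]1(C)CCC(C(C)C)=C1CC/C(=C\OS(=O)(=O)C(F)(F)F)C(=O)OCC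
F4 | step 9 | ethyl (2E)-2-{2-[(5S)-5-(hydroxymethyl)-5-methyl-2-(propan-2-yl)cyclopent-1-en-1-yl]ethyl}-3-[(trifluoromethanesulfonyl)oxy]prop-2-enoate | OC[C@@]1(C)CCC(C(C)C)=C1CC/C(=C\OS(=O)(=O)C(F)(F)F)C(=O)OCC
F5 | step 9 | ethyl (2E)-2-{2-[(5S)-5-formyl-5-methyl-2-(propan-2-yl)cyclopent-1-en-1-yl]ethyl}-3-[(trifluoromethanesulfonyl)oxy]prop-2-enoate | O=C[C@@]1(C)CCC(C(C)C)=C1CC/C(=C\OS(=O)(=O)C(F)(F)F)C(=O)OCC
F6 | step 9 | ethyl (8aS)-8-hydroxy-8a-methyl-3-(propan-2-yl)-1,2,4,5,8,8a-hexahydroazulene-6-carboxylate (C8 epimers) | CCOC(=O)C1=CC(O)[C@@]2(C)CCC(C(C)C)=C2CC1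
F7 | step 9 | ethyl (8aS)-8-[(methoxycarbonyl)oxy]-8a-methyl-3-(propan-2-yl)-1,2,4,5,8,8a-hexahydroazulene-6-carboxylate (C8 epimers) | CCOC(=O)C1=CC(OC(=O)OC)[C@@]2(C)CCC(C(C)C)=C2CC1
F8 | step 3 | tert-butyl (1S)-2-(4-ethoxy-4-oxobutyl)-2,3-dihydroxy-1-methyl-3-(propan-2-yl)cyclopentane-1-carboxylate (cis-diol) | CC(C)(C)OC(=O)[C@@]1(C)CCC(O)(C(C)C)C1(O)CCCC(=O)OCC
F9 | step 3 | cyclic thiocarbonate of F8 (2,3-O-thiocarbonyl derivative) | CC(C)(C)OC(=O)[C@@]1(C)CCC2(C(C)C)OC(=S)OC12CCCC(=O)OCC
F10 | step 2 | 1-tert-butyl 7-ethyl (2Z)-3-{[(2R)-1-(diethylamino)-3-methyl-1-oxobutan-2-yl]amino}-2-methylhept-2-enedioate | CCOC(=O)CCC/C(N[C@H](C(C)C)C(=O)N(CC)CC)=C(\C)C(=O)OC(C)(C)C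
F11 | step 2 | 1-tert-butyl 7-ethyl (2S)-3-{[(2R)-1-(diethylamino)-3-methyl-1-oxobutan-2-yl]imino}-2-methyl-2-(4-methyl-3-oxopentyl)heptanedioate | CCOC(=O)CCCC(=N[C@H](C(C)C)C(=O)N(CC)CC)[C@](C)(CCC(=O)C(C)C)C(=O)OC(C)(C)C
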